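Numbering used throughout: ring C1 = CMe2, C2 = CHBr, C3 = CH2, C4 = CHCl, C5 = alkylidene carbon, C6 = CHCl; exocyclic C7 = =CH, C8 = CH2Br.
Cuts: C8–Br and C4–Cl go back to a cis-2-ene-1,4-diol, the 1,4-adduct of the diene C4=C5–C7=C8; the ring is cut at C4–C5 (enyne metathesis), the chain at C3–C4 and C5–C7, and the C3–C2–C1–C6–C5 backbone comes from C=C cleavage of 4,4-dimethylcyclopentene.
Enabling feature: C4(Cl)–C5(=C7)–C8(Br) on the six-membered ring is a masked 1-vinylcyclohexene, which is what exo closure of alkene carbon C4 onto the alkyne C5≡C7 gives, with C8 transferred from the alkene terminus.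
Forward: ozonolysis opens the five-membered ring, the two CH2 groups flanking C1 are halogenated in turn, enyne metathesis closes the only ring, and singlet oxygen then bridges C4 and C8.
Stereochemistry: C2 and C6 by enamine catalysis with one pyrrolidine enantiomer; C4 by substrate control (oxygen anti to the pseudoaxial C6–Cl, then SN2 inversion by chloride); alkene geometry by the temporary 1,2-dioxine ring, whose O–O bond is cleaved afterwards.

Key step: step 7

Assumption: by the steric-shielding model of the enamine, (2S,5S)-2,5-diphenylpyrrolidine is taken to give the (R)-2-haloaldehydes needed in steps 2 and 5; if the sense is the opposite, the (2R,5R)-catalyst is used in both steps.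

Step 1
Reactants: 1 4,4-dimethylcyclopentene
Product: 2 5,5-dimethoxy-3,3-dimethylpentanal
Conditions: O3, TsOH·H2O (cat.), CH2Cl2/MeOH, −78 °C; NaHCO3; Me2S, −78 °C → rt
Reagents that add atoms: ozone [O-][O+]=O; methanol CO
Why: Criegee ozonolysis with terminal differentiation, in which the carbonyl oxide is trapped by methanol as a methoxy hydroperoxide, the other aldehyde is acetalised under acid and Me2S then reduces the hydroperoxide end to the free aldehyde; the alkene is symmetric, so only one product can form and no stereocentre arises.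

Step 2
Reactants: 2 5,5-dimethoxy-3,3-dimethylpentanal
Product: 4 (R)-2-bromo-5,5-dimethoxy-3,3-dimethylpentan-1-ol, via α-bromoaldehyde 3 (not isolated)
Conditions: (2S,5S)-2,5-diphenylpyrrolidine (20 mol %), PhCO2H (20 mol %), 4,4-dibromo-2,6-di-tert-butylcyclohexa-2,5-dienone, H2O, CH2Cl2/pentane, −40 °C; then NaBH4, MeOH, −40 → 0 °C
Reagents that add atoms: 4,4-dibromo-2,6-di-tert-butylcyclohexa-2,5-dien-1-one CC(C)(C)C1=CC(Br)(Br)C=C(C(C)(C)C)C1=O
Why: Organocatalytic enamine α-bromination of an aldehyde, in which the (E)-enamine of the C2-symmetric pyrrolidine is brominated on the face not shielded by the flanking phenyl group, so the future C2 bromide centre is set by the catalyst, and immediate NaBH4 reduction removes the epimerisable aldehyde.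

Step 3
Reactants: 4 (R)-2-bromo-5,5-dimethoxy-3,3-dimethylpentan-1-ol
Product: 6 (S)-4-bromo-7,7-dimethoxy-5,5-dimethylhept-1-ene, via triflate 5 (not isolated)
Conditions: Tf2O, 2,6-lutidine, CH2Cl2, −78 °C; then CH2=CHMgBr, CuBr·SMe2 (10 mol %), THF, −78 → −30 °C
Reagents that add atoms: trifluoromethanesulfonic anhydride O=S(=O)(OS(=O)(=O)C(F)(F)F)C(F)(F)F (in 5 only); vinylmagnesium bromide C=C[Mg]Br
Why: Copper-catalysed SN2 coupling of a Grignard reagent with a primary alkyl triflate, which should outrun any reaction at the neopentyl secondary bromide; the bromide centre is not touched and its descriptor changes from R to S only because the ranking of its neighbours changes.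

Step 4
Reactants: 6 (S)-4-bromo-7,7-dimethoxy-5,5-dimethylhept-1-ene
Product: 7 (S)-4-bromo-3,3-dimethylhept-6-enal
Conditions: 1 M HCl, THF, 0 °C → rt
Reagents that add atoms: water O
Why: Acid-catalysed hydrolysis of a dimethyl acetal through the oxocarbenium ion, to which the bromide, the terminal alkene and the stereocentre are inert.

Step 5
Reactants: 7 (S)-4-bromo-3,3-dimethylhept-6-enal
Product: 8 (2R,4S)-4-bromo-2-chloro-3,3-dimethylhept-6-enal
Conditions: NCS, (2S,5S)-2,5-diphenylpyrrolidine (10 mol %), CH2Cl2, 0 °C → rt; short silica plug, used at once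
Reagents that add atoms: N-chlorosuccinimide O=C1CCC(=O)N1Cl
Why: Organocatalytic enamine α-chlorination of an aldehyde, in which the same catalyst enantiomer shields the same enamine face as in step 2, so the future C6 chloride centre is set by the catalyst and not by the remote bromide centre.

Step 6
Reactants: 8 (2R,4S)-4-bromo-2-chloro-3,3-dimethylhept-6-enal
Product: 9 (3S,5S)-5-bromo-3-chloro-4,4-dimethyloct-7-en-1-yne
Conditions: dimethyl (1-diazo-2-oxopropyl)phosphonate, K2CO3, MeOH, 0 °C → rt
Reagents that add atoms: dimethyl (1-diazo-2-oxopropyl)phosphonate CC(=O)C(=[N+]=[N-])P(=O)(OC)OC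
Why: Ohira–Bestmann homologation (alkylidene carbene, 1,2-hydrogen shift), known to convert α-fluoroaldehydes into propargylic fluorides with the halide centre intact; here the chloride sits on a neopentyl carbon, which should slow both epoxide closure and enolisation, and the descriptor changes from R to S by ranking only.

Step 7
Reactants: 9 (3S,5S)-5-bromo-3-chloro-4,4-dimethyloct-7-en-1-yne
Product: 10 (4S,6S)-4-bromo-6-chloro-1-ethenyl-5,5-dimethylcyclohex-1-ene
Conditions: second-generation Grubbs catalyst RuCl2(H2IMes)(PCy3)(=CHPh) (5 mol %), ethylene (1 atm), CH2Cl2 (0.01 M), 40 °C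
Reagents that add atoms: none
Why: The ruthenium methylidene loads onto the unhindered C4 terminal alkene, the C4 alkylidene adds across the tethered alkyne C5≡C7 to a ruthenacyclobutene that opens to the C7 vinylcarbene with the C4=C5 bond in place, and methylene transfer from ethylene releases the 1,3-diene and returns the catalyst (Chauvin mechanism). The closest known reaction type is the ring-closing metathesis of terminal 1,7-enynes to 1-vinylcyclohexenes under ethylene. The single ring (C1–C6) closes in the exo mode, 6-exo-dig with respect to the alkyne, whereas the endo mode would give a seven-membered ring. No stereocentre is created: C2 (C–Br) and C6 (C–Cl) lie outside the reacting π systems and pass through unchanged, and C4 stays sp2 so that it can be set afterwards from the ring. The step needs exo over endo closure and ring closure over alkyne oligomerisation or cross-metathesis with ethylene, which the 1,7-spacing, the gem-dimethyl group at C1 (Thorpe–Ingold effect) and high dilution should secure, while the alkyl bromide and the propargylic chloride are inert to the ruthenium carbene. The product carries the diene C4=C5–C7=C8, with C8 brought in from the alkene terminus, ready for cis-1,4-functionalisation.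

Step 8
Reactants: 10 (4S,6S)-4-bromo-6-chloro-1-ethenyl-5,5-dimethylcyclohex-1-ene
Product: 12 (1R,3S,5S)-5-bromo-3-chloro-2-[(E)-2-hydroxyethylidene]-4,4-dimethylcyclohexan-1-ol, via endoperoxide 11 (not isolated)
Conditions: O2, tetraphenylporphyrin (cat.), hν (visible), CH2Cl2, −40 °C; then thiourea, MeOH, 0 °C → rt
Reagents that add atoms: dioxygen O=O
Why: [4+2] cycloaddition of singlet oxygen to the s-cis diene (hetero-Diels–Alder) followed by thiourea reduction of the O–O bond: the suprafacial addition ties C4 and C8 into one 1,2-dioxine ring, which fixes C8 cis to C4 on the new C5=C7 bond, and oxygen should reach C4 anti to the pseudoaxial C6–Cl that covers the lower face of C4, that is cis to the C2 bromide.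

Step 9
Reactants: 12 (1R,3S,5S)-5-bromo-3-chloro-2-[(E)-2-hydroxyethylidene]-4,4-dimethylcyclohexan-1-ol
Product: 13 (1R,3S,5S)-5-bromo-2-[(E)-2-(tert-butyldimethylsilyloxy)ethylidene]-3-chloro-4,4-dimethylcyclohexan-1-ol
Conditions: TBSCl (1.05 equiv), imidazole, CH2Cl2, −20 °C
Reagents that add atoms: tert-butyldimethylsilyl chloride CC(C)(C)[Si](C)(C)Cl
Why: Sterically controlled silyl ether formation, selective for the primary allylic hydroxyl over the hindered secondary one, with no stereocentre involved.

Step 10
Reactants: 13 (1R,3S,5S)-5-bromo-2-[(E)-2-(tert-butyldimethylsilyloxy)ethylidene]-3-chloro-4,4-dimethylcyclohexan-1-ol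
Product: 14 tert-butyl{(2E)-2-[(2S,4S,6S)-4-bromo-2,6-dichloro-3,3-dimethylcyclohexylidene]ethoxy}dimethylsilane
Conditions: PPh3, NCS, THF, −20 → 0 °C
Reagents that add atoms: N-chlorosuccinimide O=C1CCC(=O)N1Cl
Why: Appel-type deoxychlorination through the alkoxyphosphonium salt with SN2 inversion at C4: allylic 1,3-strain with the cis CH2OTBS arm should hold the C4–O bond axial, so chloride can enter from the lower face along an equatorial path and C4–Cl ends cis to C6–Cl.

Step 11
Reactants: 14 tert-butyl{(2E)-2-[(2S,4S,6S)-4-bromo-2,6-dichloro-3,3-dimethylcyclohexylidene]ethoxy}dimethylsilane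
Product: 15 (2S,4S,6S)-6-bromo-3-[(E)-2-bromoethylidene]-2,4-dichloro-1,1-dimethylcyclohexane
Conditions: Ph3PBr2, CH2Cl2, 0 °C → rt
Reagents that add atoms: dibromotriphenylphosphorane BrP(Br)(c1ccccc1)(c1ccccc1)c1ccccc1
Why: Direct conversion of a silyl ether into a bromide with triphenylphosphine dibromide (silyl transfer to bromide, then SN2 of bromide at the primary allylic oxyphosphonium carbon), in which the secondary halides, the three stereocentres and the alkene geometry take no part.

Compound list
1 | 4,4-dimethylcyclopentene | CC1(C)CC=CC1 | starting material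
2 | 5,5-dimethoxy-3,3-dimethylpentanal | COC(OC)CC(C)(C)CC=O | intermediate
3 | (R)-2-bromo-5,5-dimethoxy-3,3-dimethylpentanal | COC(OC)CC(C)(C)[C@@H](Br)C=O | intermediate
4 | (R)-2-bromo-5,5-dimethoxy-3,3-dimethylpentan-1-ol | COC(OC)CC(C)(C)[C@@H](Br)CO | intermediate
5 | (R)-2-bromo-5,5-dimethoxy-3,3-dimethylpentyl trifluoromethanesulfonate | COC(OC)CC(C)(C)[C@@H](Br)COS(=O)(=O)C(F)(F)F | intermediate
6 | (S)-4-bromo-7,7-dimethoxy-5,5-dimethylhept-1-ene | COC(OC)CC(C)(C)[C@@H](Br)CC=C | intermediate
7 | (S)-4-bromo-3,3-dimethylhept-6-enal | O=CCC(C)(C)[C@@H](Br)CC=C | intermediate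
8 | (2R,4S)-4-bromo-2-chloro-3,3-dimethylhept-6-enal | O=C[C@H](Cl)C(C)(C)[C@@H](Br)CC=C | intermediate
9 | (3S,5S)-5-bromo-3-chloro-4,4-dimethyloct-7-en-1-yne | C=CC[C@H](Br)C(C)(C)[C@@H](Cl)C#C | intermediate
10 | (4S,6S)-4-bromo-6-chloro-1-ethenyl-5,5-dimethylcyclohex-1-ene | CC1(C)[C@@H](Br)CC=C(C=C)[C@@H]1Cl | intermediate
11 | (5S,7S,8aR)-7-bromo-5-chloro-6,6-dimethyl-3,5,6,7,8,8a-hexahydro-1,2-benzodioxine (endoperoxide, O on C4 cis to Br) | CC1(C)[C@@H](Br)C[C@H]2OOCC=C2[C@@H]1Cl | intermediate
12 | (1R,3S,5S)-5-bromo-3-chloro-2-[(E)-2-hydroxyethylidene]-4,4-dimethylcyclohexan-1-ol (CH2OH cis to the carbinol carbon) | CC1(C)[C@@H](Br)C[C@@H](O)/C(=C\CO)[C@@H]1Cl | intermediate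
13 | (1R,3S,5S)-5-bromo-2-[(E)-2-(tert-butyldimethylsilyloxy)ethylidene]-3-chloro-4,4-dimethylcyclohexan-1-ol | CC1(C)[C@@H](Br)C[C@@H](O)/C(=C\CO[Si](C)(C)C(C)(C)C)[C@@H]1Cl | intermediate
14 | tert-butyl{(2E)-2-[(2S,4S,6S)-4-bromo-2,6-dichloro-3,3-dimethylcyclohexylidene]ethoxy}dimethylsilane | CC1(C)[C@@H](Br)C[C@H](Cl)/C(=C\CO[Si](C)(C)C(C)(C)C)[C@@H]1Cl | intermediate
15 | (2S,4S,6S)-6-bromo-3-[(E)-2-bromoethylidene]-2,4-dichloro-1,1-dimethylcyclohexane | CC1(C)[C@@H](Br)C[C@H](Cl)/C(=C\CBr)[C@@H]1Cl | target

Total step count: 11. Longest linear sequence: 11 steps (the route is linear from 1).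

Steps most likely to fail

Step 8. The ene reaction of singlet oxygen at the trisubstituted ring alkene may compete with the [4+2] addition, oxygen may add to the other diene face, and thiourea may displace the allylic chloride. The fallback sets out from 10: cis-1,4-diboration with B2pin2 and Pt(PPh3)4 in toluene at 80 °C adds both boryl groups to one face of the s-cis diene and should give the 1,4-bis(pinacolboronate) F1 with C8 cis to C4. Oxidation with NaBO3·4H2O in THF/H2O, with retention at C4, comes back to the route at 12.

Step 3. The organocopper reagent may remove the bromide by reductive elimination or E2 across the β-bromo triflate instead of substituting at carbon. The fallback sets out from 5 (made from 4 as in step 3): copper-free SN2 alkynylation with LiC≡CSiMe3 in THF/DMPU at −78 → −20 °C should give the silyl alkyne F2. K2CO3 in MeOH then removes silicon to give the terminal alkyne F3, and semihydrogenation (H2, Pd/CaCO3 poisoned with Pb(OAc)2, quinoline) comes back to the route at 6.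

Step 10. Substitution may occur with allylic transposition (attack at C7), the alkoxyphosphonium salt may eliminate toward C3, or partial ionisation may erode the inversion at C4. The fallback sets out from 10 and installs the C4 chloride without an alcohol: 1,4-chloroacetoxylation with Pd(OAc)2 (cat.), LiCl, LiOAc and p-benzoquinone in AcOH at rt. Acetate should add to C8 and chloride to C4, each anti to palladium on the open diene face, which places chloride cis to C6–Cl and gives the chloro acetate F4. The alkene geometry depends on the π-allyl isomer with C8 turned toward C4, which the C6 substituent on the central carbon should favour. K2CO3 in MeOH at 0 °C then gives the allylic alcohol F5, and CBr4/PPh3 in CH2Cl2 at 0 °C comes back to the route at 15.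

Further compounds
F1 | step 8 | 2-[(2E)-2-[(2S,4S,6R)-4-bromo-2-chloro-3,3-dimethyl-6-(4,4,5,5-tetramethyl-1,3,2-dioxaborolan-2-yl)cyclohexylidene]ethyl]-4,4,5,5-tetramethyl-1,3,2-dioxaborolane | CC1(C)[C@@H](Br)C[C@@H](B2OC(C)(C)C(C)(C)O2)/C(=C\CB2OC(C)(C)C(C)(C)O2)[C@@H]1Cl
F2 | step 3 | (S)-(4-bromo-7,7-dimethoxy-5,5-dimethylhept-1-yn-1-yl)trimethylsilane | COC(OC)CC(C)(C)[C@@H](Br)CC#C[Si](C)(C)C
F3 | step 3 | (S)-4-bromo-7,7-dimethoxy-5,5-dimethylhept-1-yne | COC(OC)CC(C)(C)[C@@H](Br)CC#C
F4 | step 10 | (2E)-2-[(2S,4S,6S)-4-bromo-2,6-dichloro-3,3-dimethylcyclohexylidene]ethyl acetate | CC1(C)[C@@H](Br)C[C@H](Cl)/C(=C\COC(C)=O)[C@@H]1Cl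
F5 | step 10 | (2E)-2-[(2S,4S,6S)-4-bromo-2,6-dichloro-3,3-dimethylcyclohexylidene]ethan-1-ol | CC1(C)[C@@H](Br)C[C@H](Cl)/C(=C\CO)[C@@H]1Cl
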